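**Assumptions:** Chiricanine C has no stereocentres. Its only stereo-element is the E-stilbene double bond, which comes from (E)-styrylboronic acid. 5-Methoxyresorcinol (3,5-dihydroxyanisole) is taken as commercially available.

## Retrosynthesis
1. Target **1** comes from a Suzuki disconnection of the styryl C(sp²)–C(sp²) bond. That gives aryl triflate **2** and (E)-2-phenylvinylboronic acid **3**.
2. Triflate **2** comes from mono-triflation of the C2-symmetric diol **4**. Diol **4** comes from double C-prenylation of 5-methoxyresorcinol **5** with prenyl bromide **6**.
3. The two prenyl positions of **5** (C4 and C6) are equivalent. Each is ortho to OMe, ortho to one OH and para to the other OH, so they are the most nucleophilic sites, and the OMe ends up flanked by the two prenyls as required.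
4. No ring is constructed; the only ring is the commercial arene. The order is C-prenylation, then desymmetrising triflation, then the Suzuki coupling that installs the alkene.

## Route

**Step 1**
Reactants: **5** 5-methoxyresorcinol; **6** prenyl bromide (2.2 equiv)
Product: **4** 4,6-bis(3-methylbut-2-en-1-yl)-5-methoxybenzene-1,3-diol
Conditions: NaOH (2.2 equiv), H2O, 0 °C → rt, 12 h
Reagents that add atoms: prenyl bromide, BrCC=C(C)C
Why: Electrophilic C-alkylation of the phenoxide in water (hydrogen-bonded O, so C- rather than O-alkylation) goes to the two equivalent, most activated positions C4 and C6. No stereocentre is formed.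

**Step 2**
Reactants: **4** diol; **7** N-phenylbis(trifluoromethanesulfonimide) (PhNTf2, 1.0 equiv)
Product: **2** 5-hydroxy-3-methoxy-2,4-bis(3-methylbut-2-en-1-yl)phenyl trifluoromethanesulfonate
Conditions: PhNTf2, Et3N, CH2Cl2, 0 °C → rt
Reagents that add atoms: PhNTf2, O=S(=O)(N(c1ccccc1)S(=O)(=O)C(F)(F)F)C(F)(F)F (adds the Tf group)
Why: O-Triflation of one of the two equivalent phenols (statistical desymmetrisation). The mild triflyl donor limits bis-triflate formation, and the prenyl alkenes, OMe and the remaining OH are untouched.

**Step 3**
Reactants: **2** aryl triflate; **3** (E)-2-phenylvinylboronic acid (1.5 equiv)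
Product: **1** Chiricanine C
Conditions: Pd(dppf)Cl2 (5 mol %), K3PO4, dioxane/H2O 10:1, 85 °C
Reagents that add atoms: none beyond the reactants (base and Pd are not retained)
Why: Suzuki–Miyaura coupling proceeds by oxidative addition into Ar–OTf, transmetalation and reductive elimination, with retention of the alkene geometry, so the E-stilbene is formed. The trisubstituted prenyl alkenes and the free phenol are tolerated. An ortho-prenyl Heck-type cyclisation is disfavoured (4-exo or 5-endo).

## Checks
- The atom count balances: C7 (**5**) + 2 × C5 (prenyl) + C8 (styryl) = C25, the formula of the target.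
- Substituent pattern of **1**: C1 styryl, C2 prenyl, C3 OMe, C4 prenyl, C5 OH, C6 H. This matches the target SMILES.
- The only stereo-element (E alkene) is set in step 3 and is not altered afterwards.

## Compound list
| No. | Name | SMILES | Role |
|---|---|---|---|
| 1 | Chiricanine C, (E)-3-hydroxy-5-methoxy-2,4-diprenylstilbene | COc1c(CC=C(C)C)c(O)cc(/C=C/c2ccccc2)c1CC=C(C)C | target |
| 2 | 5-hydroxy-3-methoxy-2,4-bis(3-methylbut-2-en-1-yl)phenyl triflate | COc1c(CC=C(C)C)c(O)cc(OS(=O)(=O)C(F)(F)F)c1CC=C(C)C | intermediate |
| 3 | (E)-2-phenylvinylboronic acid | OB(O)/C=C/c1ccccc1 | starting material |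
| 4 | 4,6-bis(3-methylbut-2-en-1-yl)-5-methoxybenzene-1,3-diol | COc1c(CC=C(C)C)c(O)cc(O)c1CC=C(C)C | intermediate |
| 5 | 5-methoxyresorcinol (3,5-dihydroxyanisole) | COc1cc(O)cc(O)c1 | starting material |
| 6 | prenyl bromide (1-bromo-3-methylbut-2-ene) | BrCC=C(C)C | starting material |
| 7 | PhNTf2 | O=S(=O)(N(c1ccccc1)S(=O)(=O)C(F)(F)F)C(F)(F)F | starting material (reagent) |

**Total steps:** 3. **Longest linear sequence:** 3.

## Three steps most likely to fail, with fallbacks
1. **Step 1 (prenylation).** Over-alkylation at C2, O-prenylation and mono-prenyl products could lower the yield.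
   - Fallback: brominate **5** with NBS at C4/C6, then couple twice with prenylzinc bromide under Pd catalysis. This replaces direct alkylation with a cross-coupling approach.
2. **Step 2 (mono-triflation).** The desymmetrisation is only statistical, so bis-triflate and unreacted diol will form.
   - Fallback: make the bis-triflate quantitatively, run a mono-selective Suzuki with 1 equiv of **3**, then cleave the remaining triflate (K2CO3, MeOH) to the phenol. The bis-triflate byproducts can be recycled.
3. **Step 3 (Suzuki).** The electron-rich, hindered triflate bearing a free phenol may undergo S–O hydrolysis or couple poorly.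
   - Fallback: Heck reaction of **2** with styrene (Pd(OAc)2, PPh3, Et3N, DMF, 100 °C), which gives the E-stilbene directly under non-aqueous conditions.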